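**Plan**

- Ring A is the central benzene: C1 bears the methide carbon Cm, C2 ring B (4-hydroxyphenyl), C5 the CH2OH group and C6 the arylethynyl arm ending in ring D. Cm carries ring C (4-hydroxyphenyl) and ring Q (the cyclohexadienone), which are tautomeric forms of one another, so in the leuco form Cm is an sp3 carbon with two 4-hydroxyphenyl groups, the pattern left when an aldehyde carbon takes up two phenols at their para carbons.
- Retrosynthesis: ring Q is reduced to the leuco triarylmethane, the C6–C(sp) bond is cut (Sonogashira), and then both Cm–aryl bonds are cut together, giving a ring A aldehyde with iodine at C6 and two molecules of phenol.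
- Ring A is cut across C1–C2 and C5–C6 into an E,E-1-aryl diene and 3-(trimethylsilyl)propynal; the diene comes from 4-hydroxybenzaldehyde by vinylogous olefination.
- Forward: diene, then [4+2]/dehydrogenation (ring A, the only ring built), iododesilylation, double phenol condensation (rings C and Q attached), Sonogashira (ring D), ester cleavage, dehydrogenation to the quinone methide.
- Stereochemistry: the target has no stereocentre. Only the E,E geometry of the diene is controlled (olefination); the sp3 centres of the cycloadduct and of the benzhydrol are erased.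

Key step: step 6

Remark: the target carries no stereodescriptor, so slow rotation about its crowded aryl bonds is not addressed; 4-ethynylphenol is taken as a stock chemical.

**Route**

Step 1
Reactants: 1 4-hydroxybenzaldehyde; 2 triethyl 4-phosphonocrotonate
Product: 3 ethyl (2E,4E)-5-(4-hydroxyphenyl)penta-2,4-dienoate
Conditions: LiN(SiMe3)2 (2.3 equiv), THF, −78 °C to rt; aq. NH4Cl
Reagents that add atoms: none
Why: Horner–Wadsworth–Emmons olefination with the γ-phosphonocrotonate anion, in which the extra base holds the phenol as its lithium phenoxide (still able to condense) and the stabilised anion should give the 2E,4E dienoate as the main isomer.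

Step 2
Reactants: 3 ethyl (2E,4E)-5-(4-hydroxyphenyl)penta-2,4-dienoate
Product: 4 (2E,4E)-5-(4-hydroxyphenyl)penta-2,4-dien-1-ol
Conditions: i-Bu2AlH (3.5 equiv), THF/CH2Cl2, −78 to 0 °C; aq. KNa tartrate
Reagents that add atoms: none
Why: i-Bu2AlH reduces conjugated esters in the 1,2 sense to allylic alcohols without touching the diene, one equivalent being spent on the phenol; the neutral work-up protects the acid-sensitive dienol.

Step 3
Reactants: 4 (2E,4E)-5-(4-hydroxyphenyl)penta-2,4-dien-1-ol
Product: 5 (2E,4E)-5-[4-(pivaloyloxy)phenyl]penta-2,4-dien-1-yl pivalate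
Conditions: PivCl (2.4 equiv), Et3N, DMAP (cat.), CH2Cl2, 0 °C to rt
Reagents that add atoms: pivaloyl chloride, CC(C)(C)C(Cl)=O
Why: DMAP-catalysed acylation of both hydroxyl groups, giving an aryl ester that deactivates ring B for the later acid step and an allylic ester that should survive heat, DDQ and ICl.

Step 4
Reactants: 5 (2E,4E)-5-[4-(pivaloyloxy)phenyl]penta-2,4-dien-1-yl pivalate; 6 3-(trimethylsilyl)propynal
Product: 8 4-[2-formyl-4-(pivaloyloxymethyl)-3-(trimethylsilyl)phenyl]phenyl pivalate, via cis-cyclohexa-1,4-diene cycloadduct 7 (not isolated)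
Conditions: 6 (1.5 equiv), BHT (cat.), toluene, 105 °C, sealed tube; then DDQ (1.2 equiv), rt
Reagents that add atoms: none
Why: Thermal Diels–Alder reaction of an E,E-1,4-disubstituted diene with an ynal, in which the conjugating aryl group places the larger HOMO coefficient on the far, CH2OPiv-bearing terminus, so this carbon should bond to the silyl-bearing β-carbon and the formyl group should end up next to the aryl-bearing carbon; the suprafacial addition gives the cis-3,6-disubstituted cyclohexa-1,4-diene, whose two sp3 centres are removed by DDQ dehydrogenation.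

Step 5
Reactants: 8 4-[2-formyl-4-(pivaloyloxymethyl)-3-(trimethylsilyl)phenyl]phenyl pivalate
Product: 9 4-[2-formyl-3-iodo-4-(pivaloyloxymethyl)phenyl]phenyl pivalate
Conditions: ICl (1.5 equiv), CH2Cl2, 0 °C to rt; aq. Na2S2O3
Reagents that add atoms: iodine monochloride, ClI
Why: Electrophilic ipso-iododesilylation, favoured at the silyl-bearing carbon by the β-silicon effect and by relief of crowding, while the acyloxy-substituted ring B should be too electron-poor to be iodinated by ICl alone.

Step 6
Reactants: 9 4-[2-formyl-3-iodo-4-(pivaloyloxymethyl)phenyl]phenyl pivalate; 10 phenol (two molecules enter)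
Product: 12 4-[2-[bis(4-hydroxyphenyl)methyl]-3-iodo-4-(pivaloyloxymethyl)phenyl]phenyl pivalate, via benzhydrol 11 (not isolated)
Conditions: phenol (20 equiv, melt), MeSO3H (0.5 equiv), 45 °C
Reagents that add atoms: none
Why: Brønsted-acid Baeyer condensation: the protonated formyl carbon of 9 is attacked by the para carbon of phenol (Friedel–Crafts hydroxyalkylation) to give benzhydrol 11, which ionises to an O-protonated quinone methide that a second phenol captures at its para carbon (Friedel–Crafts alkylation), so both Cm–aryl bonds form in one flask. The closest known reaction type is the condensation of 2,6-disubstituted benzaldehydes with phenols to the leuco forms of hydroxytriarylmethane dyes. No ring is closed and no stereocentre is created, because Cm ends with two identical 4-hydroxyphenyl groups. The step needs para attack twice, no closure of the cation onto ring B (a fluorene) and no ionisation of the benzylic ester. The cation, flanked by iodine and ring B, should select the unhindered para carbon, and phenol in large excess is a far better nucleophile than ring B, whose reactive position lies meta to the deactivating pivaloyloxy group. Iodine in place of the alkyne at C6 removes an internal π-nucleophile, and the primary pivalate on the electron-poor ring A should not ionise.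

Step 7
Reactants: 13 4-ethynylphenol
Product: 14 4-ethynylphenyl pivalate
Conditions: PivCl (1.2 equiv), Et3N, DMAP (cat.), CH2Cl2, 0 °C
Reagents that add atoms: pivaloyl chloride, CC(C)(C)C(Cl)=O
Why: Simple O-acylation, which should turn the polymerisation-prone ethynylphenol into a storable alkyne for the coupling.

Step 8
Reactants: 12 4-[2-[bis(4-hydroxyphenyl)methyl]-3-iodo-4-(pivaloyloxymethyl)phenyl]phenyl pivalate; 14 4-ethynylphenyl pivalate
Product: 15 4-[2-[bis(4-hydroxyphenyl)methyl]-4-(pivaloyloxymethyl)-3-[[4-(pivaloyloxy)phenyl]ethynyl]phenyl]phenyl pivalate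
Conditions: PdCl2(PPh3)2 (5 mol %), CuI (10 mol %), Et3N, DMF, 60 °C, argon
Reagents that add atoms: none
Why: Sonogashira coupling, in which an aryl iodide with two ortho substituents should still accept the slim copper acetylide, free phenols are tolerated under amine base, and the benzylic pivalate prevents metal-catalysed cyclisation of an alcohol onto the new alkyne.

Step 9
Reactants: 15 4-[2-[bis(4-hydroxyphenyl)methyl]-4-(pivaloyloxymethyl)-3-[[4-(pivaloyloxy)phenyl]ethynyl]phenyl]phenyl pivalate
Product: 16 leuco-selaginellin, [4'-hydroxy-4-(hydroxymethyl)-3-[(4-hydroxyphenyl)ethynyl]biphenyl-2-yl]bis(4-hydroxyphenyl)methane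
Conditions: NaOMe (8 equiv), MeOH/THF, 40 °C, argon; then AcOH
Reagents that add atoms: none
Why: Zemplén-type methanolysis of the two aryl pivalates and the benzylic pivalate; the alkyne, made electron-rich by the ring D phenoxide, should resist attack by the benzylic alkoxide in the protic medium, and exclusion of air keeps the leuco phenoxide from uncontrolled oxidation.

Step 10
Reactants: 16 leuco-selaginellin
Product: 17 selaginellin
Conditions: DDQ (1.0 equiv), THF, 0 °C
Reagents that add atoms: none
Why: DDQ dehydrogenation of a bis(4-hydroxyphenyl)methane to its quinone methide (fuchsone formation), where hydride loss from the methine activated by two para-hydroxyl groups should be much faster than oxidation of the isolated phenols of rings B and D or of the electron-poor benzylic alcohol.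

**Compound list**

1 | 4-hydroxybenzaldehyde | O=Cc1ccc(O)cc1 | starting material
2 | triethyl 4-phosphonocrotonate | CCOC(=O)/C=C/CP(=O)(OCC)OCC | starting material
3 | ethyl (2E,4E)-5-(4-hydroxyphenyl)penta-2,4-dienoate | CCOC(=O)/C=C/C=C/c1ccc(O)cc1 | intermediate
4 | (2E,4E)-5-(4-hydroxyphenyl)penta-2,4-dien-1-ol | OC/C=C/C=C/c1ccc(O)cc1 | intermediate
5 | (2E,4E)-5-[4-(pivaloyloxy)phenyl]penta-2,4-dien-1-yl pivalate | CC(C)(C)C(=O)OC/C=C/C=C/c1ccc(OC(=O)C(C)(C)C)cc1 | intermediate
6 | 3-(trimethylsilyl)propynal | C[Si](C)(C)C#CC=O | starting material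
7 | cis-4-[2-formyl-4-(pivaloyloxymethyl)-3-(trimethylsilyl)cyclohexa-2,5-dien-1-yl]phenyl pivalate (racemic, one enantiomer drawn) | O=CC1=C([Si](C)(C)C)[C@@H](COC(=O)C(C)(C)C)C=C[C@H]1c1ccc(OC(=O)C(C)(C)C)cc1 | intermediate (not isolated)
8 | 4-[2-formyl-4-(pivaloyloxymethyl)-3-(trimethylsilyl)phenyl]phenyl pivalate | O=Cc1c(-c2ccc(OC(=O)C(C)(C)C)cc2)ccc(COC(=O)C(C)(C)C)c1[Si](C)(C)C | intermediate
9 | 4-[2-formyl-3-iodo-4-(pivaloyloxymethyl)phenyl]phenyl pivalate | O=Cc1c(-c2ccc(OC(=O)C(C)(C)C)cc2)ccc(COC(=O)C(C)(C)C)c1I | intermediate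
10 | phenol | Oc1ccccc1 | starting material
11 | 4-[2-[hydroxy(4-hydroxyphenyl)methyl]-3-iodo-4-(pivaloyloxymethyl)phenyl]phenyl pivalate (racemic) | CC(C)(C)C(=O)OCc1ccc(-c2ccc(OC(=O)C(C)(C)C)cc2)c(C(O)c2ccc(O)cc2)c1I | intermediate (not isolated)
12 | 4-[2-[bis(4-hydroxyphenyl)methyl]-3-iodo-4-(pivaloyloxymethyl)phenyl]phenyl pivalate | CC(C)(C)C(=O)OCc1ccc(-c2ccc(OC(=O)C(C)(C)C)cc2)c(C(c2ccc(O)cc2)c2ccc(O)cc2)c1I | intermediate
13 | 4-ethynylphenol | C#Cc1ccc(O)cc1 | starting material
14 | 4-ethynylphenyl pivalate | C#Cc1ccc(OC(=O)C(C)(C)C)cc1 | intermediate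
15 | 4-[2-[bis(4-hydroxyphenyl)methyl]-4-(pivaloyloxymethyl)-3-[[4-(pivaloyloxy)phenyl]ethynyl]phenyl]phenyl pivalate | CC(C)(C)C(=O)OCc1ccc(-c2ccc(OC(=O)C(C)(C)C)cc2)c(C(c2ccc(O)cc2)c2ccc(O)cc2)c1C#Cc1ccc(OC(=O)C(C)(C)C)cc1 | intermediate
16 | leuco-selaginellin, [4'-hydroxy-4-(hydroxymethyl)-3-[(4-hydroxyphenyl)ethynyl]biphenyl-2-yl]bis(4-hydroxyphenyl)methane | OCc1ccc(-c2ccc(O)cc2)c(C(c2ccc(O)cc2)c2ccc(O)cc2)c1C#Cc1ccc(O)cc1 | intermediate
17 | selaginellin | O=C1C=CC(=C(c2ccc(O)cc2)c2c(-c3ccc(O)cc3)ccc(CO)c2C#Cc2ccc(O)cc2)C=C1 | target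

**Step count**

Total: 10 steps. Longest linear sequence: 9 steps (steps 1–6, then 8–10); step 7 is a one-step side branch.

**Steps most likely to fail**

1. Step 6 (key step). The first hydroxyalkylation at the di-ortho-substituted carbonyl may be slow, so that long exposure to acid allows attack at the ortho carbon of phenol, closure of the benzylic cation onto ring B, and acyl exchange of the aryl pivalate with the phenol melt.
Fallback, from 9 back to 12: the same two Cm–aryl bonds are made one at a time. Aldehyde 9 is treated with 4-(t-BuMe2SiO)C6H4MgBr in THF at −78 °C, where the aldehyde should react well before the pivalates or the aryl iodide, to give the benzhydrol 4-[2-[[4-(tert-butyldimethylsilyloxy)phenyl](hydroxy)methyl]-3-iodo-4-(pivaloyloxymethyl)phenyl]phenyl pivalate F1; this fixes the para connectivity of the first ring without acid. The benzhydrol ionises far more easily than the aldehyde condenses, so the second aryl group can be introduced cold and briefly: phenol 10 (5 equiv) and TsOH·H2O (10 mol %) in (CF3)2CHOH/CH2Cl2 at 0 °C should give the triarylmethane 4-[2-[[4-(tert-butyldimethylsilyloxy)phenyl](4-hydroxyphenyl)methyl]-3-iodo-4-(pivaloyloxymethyl)phenyl]phenyl pivalate F2. KHF2 in MeOH at rt, which cleaves aryl silyl ethers and leaves pivalates alone, then returns 12.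

2. Step 4. The hindered β-silyl ynal may add too slowly to a diene substituted at both termini, and at the temperature then needed the regiochemical preference set by the aryl group may erode and the ynal may oligomerise.
Fallback, from 5 back to 15: silicon is dropped and the halogen is placed by directed C–H functionalisation. Diene 5 and unhindered propynal with BF3·OEt2 (20 mol %) in CH2Cl2 at −40 °C should give the cycloadduct cis-4-[2-formyl-4-(pivaloyloxymethyl)cyclohexa-2,5-dien-1-yl]phenyl pivalate F3; the acid-complexed ynal is more polarised, which should sharpen the orientation. DDQ in the same flask should give 4-[2-formyl-4-(pivaloyloxymethyl)phenyl]phenyl pivalate F4. The only free position ortho to the formyl group is C6, so ortho C–H bromination through a transient imine (NBS, Pd(OAc)2 10 mol %, catalytic 2-amino-5-chlorobenzotrifluoride, ClCH2CH2Cl/AcOH, 60 °C) should give 4-[3-bromo-2-formyl-4-(pivaloyloxymethyl)phenyl]phenyl pivalate F5. Under the conditions of step 6 this should pass through the benzhydrol 4-[3-bromo-2-[hydroxy(4-hydroxyphenyl)methyl]-4-(pivaloyloxymethyl)phenyl]phenyl pivalate F6 to 4-[2-[bis(4-hydroxyphenyl)methyl]-3-bromo-4-(pivaloyloxymethyl)phenyl]phenyl pivalate F7. Coupling of the hindered bromide with 14 under more active conditions (Pd(PhCN)2Cl2, P(t-Bu)3, CuI, i-Pr2NH, dioxane, 60 °C) rejoins the route at 15; step 5 is no longer needed.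

3. Step 5. Ipso attack of the iodine electrophile on a ring deactivated by the ortho formyl group may be slower than protodesilylation by HCl formed in the flask or than iodination of ring B.
Fallback, from 8 back to 9: the formyl group is lowered in oxidation level for the substitution. NaBH4 in MeOH/THF at 0 °C (pivalates should survive) gives 4-[2-(hydroxymethyl)-4-(pivaloyloxymethyl)-3-(trimethylsilyl)phenyl]phenyl pivalate F8, whose ring A is no longer deactivated by a carbonyl group. ICl in CH2Cl2 at 0 °C should then give 4-[2-(hydroxymethyl)-3-iodo-4-(pivaloyloxymethyl)phenyl]phenyl pivalate F9, and Dess–Martin periodinane in CH2Cl2 returns 9.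

**Further compounds**

F1 | step 6 | 4-[2-[[4-(tert-butyldimethylsilyloxy)phenyl](hydroxy)methyl]-3-iodo-4-(pivaloyloxymethyl)phenyl]phenyl pivalate (racemic) | CC(C)(C)C(=O)OCc1ccc(-c2ccc(OC(=O)C(C)(C)C)cc2)c(C(O)c2ccc(O[Si](C)(C)C(C)(C)C)cc2)c1I
F2 | step 6 | 4-[2-[[4-(tert-butyldimethylsilyloxy)phenyl](4-hydroxyphenyl)methyl]-3-iodo-4-(pivaloyloxymethyl)phenyl]phenyl pivalate (racemic) | CC(C)(C)C(=O)OCc1ccc(-c2ccc(OC(=O)C(C)(C)C)cc2)c(C(c2ccc(O)cc2)c2ccc(O[Si](C)(C)C(C)(C)C)cc2)c1I
F3 | step 4 | cis-4-[2-formyl-4-(pivaloyloxymethyl)cyclohexa-2,5-dien-1-yl]phenyl pivalate (racemic, one enantiomer drawn) | O=CC1=C[C@@H](COC(=O)C(C)(C)C)C=C[C@H]1c1ccc(OC(=O)C(C)(C)C)cc1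
F4 | step 4 | 4-[2-formyl-4-(pivaloyloxymethyl)phenyl]phenyl pivalate | O=Cc1cc(COC(=O)C(C)(C)C)ccc1-c1ccc(OC(=O)C(C)(C)C)cc1
F5 | step 4 | 4-[3-bromo-2-formyl-4-(pivaloyloxymethyl)phenyl]phenyl pivalate | O=Cc1c(-c2ccc(OC(=O)C(C)(C)C)cc2)ccc(COC(=O)C(C)(C)C)c1Br
F6 | step 4 | 4-[3-bromo-2-[hydroxy(4-hydroxyphenyl)methyl]-4-(pivaloyloxymethyl)phenyl]phenyl pivalate (racemic) | CC(C)(C)C(=O)OCc1ccc(-c2ccc(OC(=O)C(C)(C)C)cc2)c(C(O)c2ccc(O)cc2)c1Br
F7 | step 4 | 4-[2-[bis(4-hydroxyphenyl)methyl]-3-bromo-4-(pivaloyloxymethyl)phenyl]phenyl pivalate | CC(C)(C)C(=O)OCc1ccc(-c2ccc(OC(=O)C(C)(C)C)cc2)c(C(c2ccc(O)cc2)c2ccc(O)cc2)c1Br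
F8 | step 5 | 4-[2-(hydroxymethyl)-4-(pivaloyloxymethyl)-3-(trimethylsilyl)phenyl]phenyl pivalate | OCc1c(-c2ccc(OC(=O)C(C)(C)C)cc2)ccc(COC(=O)C(C)(C)C)c1[Si](C)(C)C
F9 | step 5 | 4-[2-(hydroxymethyl)-3-iodo-4-(pivaloyloxymethyl)phenyl]phenyl pivalate | OCc1c(-c2ccc(OC(=O)C(C)(C)C)cc2)ccc(COC(=O)C(C)(C)C)c1I
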